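The runs come from a simulation from invented constants; noise was put on by code.

You cannot draw more J from a flask than the X that has gone from it, so here you count what stays rather than what forms.

all flasks: D 2.9 mM (held)

|  | X | remark | time |
|---|---|---|---|
| amber | 5 mM | run made earlier |  |
| green | 7.5 mM | run made earlier |  |
| flask | 10 mM |  | 5.0 d |

| run | time / d | J / % | X / % |
|---|---|---|---|
| amber | 0.500 | 23.2 | 78.0 |
| amber | 0.833 | 31.8 | 70.2 |
| amber | 1.67 | 36.4 | 64.7 |
| amber | 3.00 | 39.3 | 60.0 |
| amber | 6.00 | 36.9 | 61.5 |
| green | 1.25 | 33.9 | 64.5 |
| green | 2.50 | 36.2 | 62.6 |
| green | 4.00 | 40.0 | 61.3 |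
| green | 5.00 | 36.8 | 60.3 |
| green | 6.00 | 38.1 | 61.7 |

(scatter of a reading: 1 percentage point)

- the numbers in the tables scatter by 1 percentage point (one standard deviation)
- at the start none of D is in solution

- maple: doubling the saturation concentration of D, all else as stated
- cedar: doubling the transfer coefficient of D, all else as stated

- amount of J at 5.0 d, in percent of the X charged
- the change that raises the amount of J at 5.0 d, in percent of the X charged most ("none" if none brings more than 2 percentage points) (maple / cedar / none)
- amount of J at 5.0 d, in percent of the X charged, after maple

The late readings, from 3.00 d in amber and 4.00 d in green, average 61.0% of the charged X, and this share still free once X stops moving is your fraction left (one minus the equilibrium conversion). Amber holds 60.7% and green 61.1%, about the same, though their charges differ, so with D held as in both runs I carry the share to 10 mM, a step beyond both charges, and to 5.0 d, later than amber's 3.00 d.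

The crude ceiling for J is the whole charge and the crude floor is nothing. Two standard errors on the fraction left lower the ceiling to 39.9%, and the late J readings, less the same margin, raise the floor to 37.3%. I commit to 39.0%. The saturation concentration of D was never varied, so I assume that J over X follows it: the ratio 0.640 doubles under maple, the fraction left falls to 43.8%, and J reaches 56.2%, a gain above 2 percentage points. I take cedar to act on the speed of the approach, and the amber and green readings sit level from 3.00 d, earlier than 5.0 d, so I choose maple.

The forecast gives 38%, inside the bracket and a little below my figure, with maple and 55%, calling the plateau “not a supply limit”.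

The flask gives 38.9% of J at 5.0 d, inside the bracket, and 56.1% after maple; maple gains 17 points and cedar 0 points.

    D ⇌ Q, rate k1*(csat - [Q]) (kL = 3.70 × 10⁻⁴ s⁻¹)
    X + Q ⇌ J (K = 220 M⁻¹, k = 0.00290 M⁻¹ s⁻¹)

Here Q is the dissolved D. The forward half-life of X along the path to J, 0.95 d at 5.00 d, is shorter than the flask's 5.0 d, and that path has 99% of its turnover behind it at 2.50 d. X in the flask stands at 61.1% at 5.00 d with [Q] at 2.90 mM. The same flask read at 1.25 d still holds 66% of its X, 4.7 points above the fraction left.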